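**Plan**

1. Retrosynthesis: the catechol (two MOM ethers) and the enal (cinnamate, then allylic alcohol) are unmasked last. The dihydrofuran ring is cut at C2–C3 (carbenoid C–H insertion), then C3a–C3 (aryl iodide + ethyl diazoacetate), O1–C2 (Mitsunobu ether) and the side-chain C=C (Wittig), back to 5-iodovanillin and 5-hydroxyvanillin.
2. Forward: both benzene rings are bought. The ether link, the cinnamate and the diazo ester are installed in turn, then the only ring that is built, the dihydrofuran ring, closes by rhodium carbenoid insertion into the C2–H bond. Oxidation levels are then adjusted (i-Bu2AlH, MnO2) and the MOM groups removed.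
3. Enabling feature: C2 carries both O1 and the trioxygenated aryl ring, so in the open form it is a doubly activated benzylic ether CH2 lying 1,5 to C3. C3 is benzylic to ring A (the benzo ring) and bears a carbon (the later CH2OH) that can stand at the ester level, which makes C3 accessible as a donor/acceptor carbene.
4. Stereochemistry: C2 (R) comes from the chiral dirhodium carboxylate in the insertion, which gives the cis ester. C3 is then epimerized to the trans ester under thermodynamic control. The E alkene comes from the stabilized ylide.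

Key step: step 6

Assumption: Rh2(S-PTTL)4 is taken to induce the (2R) configuration by analogy with related 2-(benzyloxy)phenyl diazoacetates, and the ethyl ester is assumed to behave like a methyl ester; were the sense opposite on this substrate, Rh2(R-PTTL)4 would be used.

**Route**

Step 1
Reactants: 1 5-hydroxyvanillin (3,4-dihydroxy-5-methoxybenzaldehyde)
Product: 2 bis-MOM aldehyde, 3-methoxy-4,5-bis(methoxymethoxy)benzaldehyde
Conditions: MOMCl (3 equiv), i-Pr2NEt (4 equiv), CH2Cl2, 0 °C to rt
Reagents that add atoms: chloromethyl methyl ether, COCCl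
Why: Both phenols are O-alkylated by the reactive α-chloro ether under amine base (Williamson-type alkylation), giving base- and hydride-stable acetal groups that lie out of intramolecular reach of the later carbenoid, while the aldehyde is untouched.

Step 2
Reactants: 2 bis-MOM aldehyde
Product: 3 benzylic alcohol, [3-methoxy-4,5-bis(methoxymethoxy)phenyl]methanol
Conditions: NaBH4, MeOH, 0 °C
Reagents that add atoms: none
Why: Borohydride reduction converts the aryl aldehyde chemoselectively into the benzylic alcohol and leaves the MOM acetals alone.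

Step 3
Reactants: 3 benzylic alcohol; 4 5-iodovanillin (4-hydroxy-3-iodo-5-methoxybenzaldehyde)
Product: 5 aryl benzyl ether, 3-iodo-5-methoxy-4-{[3-methoxy-4,5-bis(methoxymethoxy)phenyl]methoxy}benzaldehyde
Conditions: PPh3, DIAD, THF, 0 °C to rt
Reagents that add atoms: none
Why: Mitsunobu etherification, in which the phenol of 4, made acidic by the para formyl and ortho iodo groups, is a good pronucleophile for the alkoxyphosphonium ion of the primary benzylic alcohol 3, and the neutral conditions spare the aldehyde and the MOM acetals.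

Step 4
Reactants: 5 aryl benzyl ether
Product: 6 iodo cinnamate, ethyl (E)-3-(3-iodo-5-methoxy-4-{[3-methoxy-4,5-bis(methoxymethoxy)phenyl]methoxy}phenyl)prop-2-enoate
Conditions: Ph3P=CHCO2Et, toluene, 80 °C
Reagents that add atoms: ethyl (triphenylphosphoranylidene)acetate, CCOC(=O)C=P(c1ccccc1)(c1ccccc1)c1ccccc1
Why: Wittig olefination of the unhindered aryl aldehyde with a stabilized ylide should give the E cinnamate, an electron-poor alkene chosen because it resists the electrophilic carbenoid of step 6.

Step 5
Reactants: 6 iodo cinnamate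
Product: 7 aryl diazoacetate, ethyl (E)-3-[3-(1-diazo-2-ethoxy-2-oxoethyl)-5-methoxy-4-{[3-methoxy-4,5-bis(methoxymethoxy)phenyl]methoxy}phenyl]prop-2-enoate
Conditions: ethyl diazoacetate (1.5 equiv), Pd(PPh3)4 (5 mol %), Ag2CO3 (0.5 equiv), Et3N, toluene, rt
Reagents that add atoms: ethyl diazoacetate, CCOC(=O)C=[N+]=[N-]
Why: Palladium-catalysed cross-coupling of an aryl iodide with the C–H bond of an acceptor diazo compound, in which oxidative addition, silver-assisted transfer of the diazoacetate carbon to palladium and reductive elimination at room temperature outrun loss of N2, so the diazo group is kept and the cinnamate and MOM groups do not react.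

Step 6
Reactants: 7 aryl diazoacetate
Product: 8 cis ester, ethyl (2R,3S)-5-[(E)-3-ethoxy-3-oxoprop-1-en-1-yl]-7-methoxy-2-[3-methoxy-4,5-bis(methoxymethoxy)phenyl]-2,3-dihydro-1-benzofuran-3-carboxylate
Conditions: Rh2(S-PTTL)4 (dirhodium tetrakis[N-phthaloyl-(S)-tert-leucinate], 2 mol %), toluene, slow addition of 7, −78 to −40 °C
Reagents that add atoms: none
Why: The catalyst expels N2 from 7 to give an electrophilic donor/acceptor rhodium carbenoid at the future C3, which takes a hydride-like hydrogen from the benzylic OCH2 carbon (the future C2) in a concerted, asynchronous three-centre transition state and forms the C2–C3 bond with return of the catalyst. The closest known reaction type is the enantioselective intramolecular 1,5 C–H insertion of 2-(benzyloxy)phenyl diazoacetates to cis-2-aryl-2,3-dihydrobenzofuran-3-carboxylates under chiral dirhodium carboxylate catalysis. The one ring formed, the dihydrofuran ring, closes by 1,5-insertion through a five-membered array (carbenoid carbon, C3a, C7a, O1, C2), the ether oxygen itself lying too close to give a stable ylide ring. C2 is set by the chiral carboxylate ligands, which distinguish the two enantiotopic benzylic hydrogens, and C3 is set relative to C2 by the kinetic preference of the insertion transition state for aryl and ester on the same face. The step needs site selectivity for the OCH2Ar hydrogens over the MOM and methoxy C–H bonds, the cinnamate double bond and the arenes, which should be secured by the double activation of that CH2 (O1 and the electron-rich aryl ring), its 1,5 relation to the carbenoid, the electron-poor alkene, low temperature and dilution, while the enantioselectivity rests on the catalyst alone.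

Step 7
Reactants: 8 cis ester
Product: 9 trans ester, ethyl (2R,3R)-5-[(E)-3-ethoxy-3-oxoprop-1-en-1-yl]-7-methoxy-2-[3-methoxy-4,5-bis(methoxymethoxy)phenyl]-2,3-dihydro-1-benzofuran-3-carboxylate
Conditions: NaOEt (0.2 equiv), EtOH, 0 °C to rt; AcOH quench
Reagents that add atoms: none
Why: Base-mediated epimerization through the C3 ester enolate (C3–H is benzylic and α to the ester) should equilibrate the kinetic cis ester to the more stable trans ester without touching C2, with ethoxide matching both ester groups and sub-stoichiometric base at low temperature meant to suppress β-elimination of the O1 aryloxide from the enolate.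

Step 8
Reactants: 9 trans ester
Product: 10 diol, (E)-3-{(2R,3S)-3-(hydroxymethyl)-7-methoxy-2-[3-methoxy-4,5-bis(methoxymethoxy)phenyl]-2,3-dihydro-1-benzofuran-5-yl}prop-2-en-1-ol
Conditions: i-Bu2AlH (6 equiv), CH2Cl2, −78 to −20 °C; aq. potassium sodium tartrate
Reagents that add atoms: none
Why: i-Bu2AlH reduces both esters to primary alcohols, the cinnamate by 1,2-addition to the allylic alcohol, without touching the MOM acetals or the stereocenters, and the C3 descriptor changes from R to S only because CH2OH ranks below C2.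

Step 9
Reactants: 10 diol
Product: 11 protected enal, (E)-3-{(2R,3S)-3-(hydroxymethyl)-7-methoxy-2-[3-methoxy-4,5-bis(methoxymethoxy)phenyl]-2,3-dihydro-1-benzofuran-5-yl}prop-2-enal
Conditions: activated MnO2 (excess), CH2Cl2, rt
Reagents that add atoms: none
Why: MnO2 oxidizes allylic (cinnamyl) alcohols selectively, so the enal should form with retention of the E geometry while the saturated primary alcohol on C3 stays.

Step 10
Reactants: 11 protected enal
Product: 12 cassyformin, (E)-3-[(2R,3S)-2-(3,4-dihydroxy-5-methoxyphenyl)-3-(hydroxymethyl)-7-methoxy-2,3-dihydro-1-benzofuran-5-yl]prop-2-enal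
Conditions: 3 M aq. HCl, THF, 40 °C, under argon
Reagents that add atoms: none
Why: Acid-catalysed hydrolysis of the two aryl MOM acetals in aqueous THF should release the catechol without an alcohol cosolvent that could acetalize the enal, and the trans arrangement at C2 and C3 is the thermodynamically preferred one and should persist.

**Compound list**

1 | 5-hydroxyvanillin (3,4-dihydroxy-5-methoxybenzaldehyde) | COc1cc(C=O)cc(O)c1O | starting material
2 | 3-methoxy-4,5-bis(methoxymethoxy)benzaldehyde | COCOc1cc(C=O)cc(OC)c1OCOC | intermediate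
3 | [3-methoxy-4,5-bis(methoxymethoxy)phenyl]methanol | COCOc1cc(CO)cc(OC)c1OCOC | intermediate
4 | 5-iodovanillin (4-hydroxy-3-iodo-5-methoxybenzaldehyde) | COc1cc(C=O)cc(I)c1O | starting material
5 | 3-iodo-5-methoxy-4-{[3-methoxy-4,5-bis(methoxymethoxy)phenyl]methoxy}benzaldehyde | COc1cc(C=O)cc(I)c1OCc1cc(OC)c(OCOC)c(OCOC)c1 | intermediate
6 | ethyl (E)-3-(3-iodo-5-methoxy-4-{[3-methoxy-4,5-bis(methoxymethoxy)phenyl]methoxy}phenyl)prop-2-enoate | CCOC(=O)/C=C/c1cc(I)c(OCc2cc(OC)c(OCOC)c(OCOC)c2)c(OC)c1 | intermediate
7 | ethyl (E)-3-[3-(1-diazo-2-ethoxy-2-oxoethyl)-5-methoxy-4-{[3-methoxy-4,5-bis(methoxymethoxy)phenyl]methoxy}phenyl]prop-2-enoate | CCOC(=O)/C=C/c1cc(OC)c(OCc2cc(OC)c(OCOC)c(OCOC)c2)c(C(=[N+]=[N-])C(=O)OCC)c1 | intermediate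
8 | ethyl (2R,3S)-5-[(E)-3-ethoxy-3-oxoprop-1-en-1-yl]-7-methoxy-2-[3-methoxy-4,5-bis(methoxymethoxy)phenyl]-2,3-dihydro-1-benzofuran-3-carboxylate (cis) | COc1cc([C@@H]2Oc3c(OC)cc(/C=C/C(=O)OCC)cc3[C@@H]2C(=O)OCC)cc(OCOC)c1OCOC | intermediate
9 | ethyl (2R,3R)-5-[(E)-3-ethoxy-3-oxoprop-1-en-1-yl]-7-methoxy-2-[3-methoxy-4,5-bis(methoxymethoxy)phenyl]-2,3-dihydro-1-benzofuran-3-carboxylate (trans) | COc1cc([C@@H]2Oc3c(OC)cc(/C=C/C(=O)OCC)cc3[C@H]2C(=O)OCC)cc(OCOC)c1OCOC | intermediate
10 | (E)-3-{(2R,3S)-3-(hydroxymethyl)-7-methoxy-2-[3-methoxy-4,5-bis(methoxymethoxy)phenyl]-2,3-dihydro-1-benzofuran-5-yl}prop-2-en-1-ol | COc1cc([C@@H]2Oc3c(OC)cc(/C=C/CO)cc3[C@H]2CO)cc(OCOC)c1OCOC | intermediate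
11 | (E)-3-{(2R,3S)-3-(hydroxymethyl)-7-methoxy-2-[3-methoxy-4,5-bis(methoxymethoxy)phenyl]-2,3-dihydro-1-benzofuran-5-yl}prop-2-enal | COc1cc([C@@H]2Oc3c(OC)cc(/C=C/C=O)cc3[C@H]2CO)cc(OCOC)c1OCOC | intermediate
12 | cassyformin, (E)-3-[(2R,3S)-2-(3,4-dihydroxy-5-methoxyphenyl)-3-(hydroxymethyl)-7-methoxy-2,3-dihydro-1-benzofuran-5-yl]prop-2-enal | COc1cc([C@@H]2Oc3c(OC)cc(/C=C/C=O)cc3[C@H]2CO)cc(O)c1O | target

**Step count**

Total steps: 10. Longest linear sequence: 10 steps (1 to 12; 4 enters at step 3).

**Steps most likely to fail**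

1. Step 6. The doubly activated, electron-rich benzylic C–H bond may react through so early a transition state that the catalyst distinguishes the two hydrogens poorly, or the carbenoid may be lost to dimerization before insertion. The fallback replaces catalyst control by auxiliary control with a matched catalyst and gives the trans series directly; it sets out from 6 and comes back at 10.
   - Methyl (R)-lactate and pyrrolidine (neat, rt) should give the auxiliary alcohol (R)-2-hydroxy-1-(pyrrolidin-1-yl)propan-1-one F1.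
   - Bromoacetyl bromide and NaHCO3 in MeCN should give the bromoacetate (R)-1-oxo-1-(pyrrolidin-1-yl)propan-2-yl 2-bromoacetate F2.
   - N,N'-bis(p-toluenesulfonyl)hydrazine and DBU in THF should give the diazoacetate (R)-1-oxo-1-(pyrrolidin-1-yl)propan-2-yl 2-diazoacetate F3.
   - Coupling of the diazoacetate with iodide 6 under the conditions of step 5 should give the auxiliary-bearing aryl diazoacetate F4.
   - The matched enantiomer of Rh2(DOSP)4 (dirhodium tetrakis[N-(4-dodecylbenzenesulfonyl)prolinate]) in CH2Cl2 should convert it by double stereodifferentiation into the trans (2R,3R) auxiliary ester F5. This auxiliary is taken as the one for the (2R,3R) series by analogy with related lactamide-directed insertions, and its mirror image would be used if the sense were the reverse.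
   - i-Bu2AlH (CH2Cl2, −78 °C) reduces both ester groups, releases the auxiliary alcohol and returns diol 10, so step 7 is bypassed as well.

2. Step 5. Transfer of the diazoacetate carbon to palladium may be slow at the ortho-alkoxy iodide, so that loss of N2 through palladium carbene pathways or dipolar addition of ethyl diazoacetate to the cinnamate takes over. The fallback sets out from 6 and comes back at 7.
   - Negishi coupling of 6 with the Reformatsky reagent BrZnCH2CO2Et (from ethyl bromoacetate and zinc; Pd2(dba)3, XPhos, THF, 60 °C) should give the arylacetate ethyl (E)-3-[3-(2-ethoxy-2-oxoethyl)-5-methoxy-4-{[3-methoxy-4,5-bis(methoxymethoxy)phenyl]methoxy}phenyl]prop-2-enoate F6.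
   - Regitz diazo transfer (p-acetamidobenzenesulfonyl azide, DBU, MeCN, 0 °C to rt) then gives 7.

3. Step 10. Acid may ionize the C2–O1 bond of the para-oxygenated benzylic ether, the released formaldehyde may hydroxymethylate the freed electron-rich catechol ring, and the enal may suffer under acid. The fallback moves the acid step to the robust diester stage and ends with a fluoride deprotection; it sets out from 9 and comes back at 12.
   - Aqueous HCl in THF on 9 should give the catechol diester ethyl (2R,3R)-2-(3,4-dihydroxy-5-methoxyphenyl)-5-[(E)-3-ethoxy-3-oxoprop-1-en-1-yl]-7-methoxy-2,3-dihydro-1-benzofuran-3-carboxylate F7.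
   - TBSCl and imidazole in DMF should give the bis-silyl diester F8.
   - i-Bu2AlH (CH2Cl2, −78 °C) should give the bis-silyl diol F9.
   - MnO2 (CH2Cl2, rt) should give the bis-silyl enal F10.
   - Et3N·3HF in THF at 0 °C should remove both silyl groups and give 12.

**Further compounds**

F1 | step 6 | (R)-2-hydroxy-1-(pyrrolidin-1-yl)propan-1-one | C[C@@H](O)C(=O)N1CCCC1
F2 | step 6 | (R)-1-oxo-1-(pyrrolidin-1-yl)propan-2-yl 2-bromoacetate | C[C@@H](OC(=O)CBr)C(=O)N1CCCC1
F3 | step 6 | (R)-1-oxo-1-(pyrrolidin-1-yl)propan-2-yl 2-diazoacetate | C[C@@H](OC(=O)C=[N+]=[N-])C(=O)N1CCCC1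
F4 | step 6 | ethyl (E)-3-[3-(1-diazo-2-oxo-2-{[(R)-1-oxo-1-(pyrrolidin-1-yl)propan-2-yl]oxy}ethyl)-5-methoxy-4-{[3-methoxy-4,5-bis(methoxymethoxy)phenyl]methoxy}phenyl]prop-2-enoate | CCOC(=O)/C=C/c1cc(OC)c(OCc2cc(OC)c(OCOC)c(OCOC)c2)c(C(=[N+]=[N-])C(=O)O[C@H](C)C(=O)N2CCCC2)c1
F5 | step 6 | (R)-1-oxo-1-(pyrrolidin-1-yl)propan-2-yl (2R,3R)-5-[(E)-3-ethoxy-3-oxoprop-1-en-1-yl]-7-methoxy-2-[3-methoxy-4,5-bis(methoxymethoxy)phenyl]-2,3-dihydro-1-benzofuran-3-carboxylate | COc1cc([C@@H]2Oc3c(OC)cc(/C=C/C(=O)OCC)cc3[C@H]2C(=O)O[C@H](C)C(=O)N2CCCC2)cc(OCOC)c1OCOC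
F6 | step 5 | ethyl (E)-3-[3-(2-ethoxy-2-oxoethyl)-5-methoxy-4-{[3-methoxy-4,5-bis(methoxymethoxy)phenyl]methoxy}phenyl]prop-2-enoate | CCOC(=O)/C=C/c1cc(OC)c(OCc2cc(OC)c(OCOC)c(OCOC)c2)c(CC(=O)OCC)c1
F7 | step 10 | ethyl (2R,3R)-2-(3,4-dihydroxy-5-methoxyphenyl)-5-[(E)-3-ethoxy-3-oxoprop-1-en-1-yl]-7-methoxy-2,3-dihydro-1-benzofuran-3-carboxylate | COc1cc([C@@H]2Oc3c(OC)cc(/C=C/C(=O)OCC)cc3[C@H]2C(=O)OCC)cc(O)c1O
F8 | step 10 | ethyl (2R,3R)-2-[3,4-bis(tert-butyldimethylsilyloxy)-5-methoxyphenyl]-5-[(E)-3-ethoxy-3-oxoprop-1-en-1-yl]-7-methoxy-2,3-dihydro-1-benzofuran-3-carboxylate | COc1cc([C@@H]2Oc3c(OC)cc(/C=C/C(=O)OCC)cc3[C@H]2C(=O)OCC)cc(O[Si](C)(C)C(C)(C)C)c1O[Si](C)(C)C(C)(C)C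
F9 | step 10 | (E)-3-{(2R,3S)-2-[3,4-bis(tert-butyldimethylsilyloxy)-5-methoxyphenyl]-3-(hydroxymethyl)-7-methoxy-2,3-dihydro-1-benzofuran-5-yl}prop-2-en-1-ol | COc1cc([C@@H]2Oc3c(OC)cc(/C=C/CO)cc3[C@H]2CO)cc(O[Si](C)(C)C(C)(C)C)c1O[Si](C)(C)C(C)(C)C
F10 | step 10 | (E)-3-{(2R,3S)-2-[3,4-bis(tert-butyldimethylsilyloxy)-5-methoxyphenyl]-3-(hydroxymethyl)-7-methoxy-2,3-dihydro-1-benzofuran-5-yl}prop-2-enal | COc1cc([C@@H]2Oc3c(OC)cc(/C=C/C=O)cc3[C@H]2CO)cc(O[Si](C)(C)C(C)(C)C)c1O[Si](C)(C)C(C)(C)C
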